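**Assumption:** the keto–enol form drawn for the diarylheptanoid is the tautomer curcuminoids adopt spontaneously, and only reactants, intermediates and the target carry numbers (reagents do not).

## Retrosynthetic overview

1. Target ⇒ silyl ether 11 ⇒ curcumin (10) + cis-allylic alcohol 9: the C–OAr bond is made by a protecting-group-free Mitsunobu mono-etherification that desymmetrises curcumin and inverts the carbinol.
2. 9 ⇒ silyloxy-enone 5 + dienone 8: one-pot kinetic Michael addition, then reduction of the ring ketone while the side-chain ketone is masked as its enolate. The ring C–C(side chain) bond and three stereocentres are set from the one carbinol centre of 5.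
3. 5 ⇒ 4-methoxy-2-methylphenol (1): oxidative dearomatisation to a quinone monoketal differentiates the two ring oxygens; mono-hydrogenation and CBS reduction follow.
4. Rings: none is constructed. The cyclohexene is the dearomatised ring of phenol 1 (first); the two aryl rings arrive intact with curcumin (last).

## Route

**Step 1**
Reactants: 1, 4-methoxy-2-methylphenol
Product: 2, 4,4-dimethoxy-2-methylcyclohexa-2,5-dien-1-one
Conditions: PhI(OAc)2 (1.1 equiv), MeOH, 0 °C
Reagents that add atoms: methanol, CO
Why: Hypervalent-iodine oxidative dearomatisation of a p-methoxyphenol to a p-quinone monoketal turns the arene into the future terpenoid ring with its two oxygens differentiated (free enone C=O next to the methyl-bearing carbon, ketal para to it); no stereocentre is formed.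

**Step 2**
Reactants: 2
Product: 3, 4,4-dimethoxy-2-methylcyclohex-2-en-1-one
Conditions: H2 (1 atm), (Ph3P)3RhCl (5 mol%), benzene, rt
Reagents that add atoms: none
Why: Chemoselective homogeneous hydrogenation with Wilkinson's catalyst should saturate the unhindered 1,2-disubstituted alkene faster than the trisubstituted methyl-bearing one and, unlike Pd/C, should avoid reductive re-aromatisation; no stereocentre is formed.

**Step 3**
Reactants: 3
Product: 4, (S)-4-hydroxy-3-methylcyclohex-2-en-1-one
Conditions: (R)-Me-CBS (10 mol%), catecholborane, toluene, −78 °C; then 1 M HCl, THF, 0 °C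
Reagents that add atoms: water, O (ketal hydrolysis)
Why: Corey–Bakshi–Shibata reduction of an α-substituted cyclohexenone, with the α-methylvinyl arm as the large group, gives the (S)-allylic alcohol with the (R)-catalyst (this sets the ring carbinol centre), and the acidic work-up hydrolyses the ketal so its carbon becomes the enone carbonyl.

**Step 4**
Reactants: 4
Product: 5, (S)-4-[(tert-butyldimethylsilyl)oxy]-3-methylcyclohex-2-en-1-one
Conditions: TBSCl, imidazole, DMF, rt
Reagents that add atoms: tert-butyldimethylsilyl chloride, CC(C)(C)[Si](C)(C)Cl
Why: Standard imidazole-promoted silyl ether formation protects the only hydroxyl so that the later etherification addresses a single alcohol; the stereocentre is untouched.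

**Step 5**
Reactants: 6, (E)-but-2-enoyl chloride; 7, 2-methylprop-1-enylmagnesium bromide
Product: 8, (E)-2-methylhepta-2,5-dien-4-one
Conditions: 7, ZnCl2, THF, 0 °C; then 6, Pd(PPh3)4 (2 mol%), 0 °C → rt
Reagents that add atoms: none beyond the two listed reactants
Why: Negishi acylation (Pd-catalysed coupling of an acyl chloride with an alkenylzinc) gives the cross-conjugated dienone without conjugate addition and keeps the E geometry.

**Step 6**
Reactants: 5; 8
Product: 9, (1S,4S,6R)-4-[(tert-butyldimethylsilyl)oxy]-3-methyl-6-[(2S)-6-methyl-4-oxohept-5-en-2-yl]cyclohex-2-en-1-ol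
Conditions: LDA (1.05 equiv), THF, −78 °C; 8, −78 → −40 °C; re-cool to −78 °C, L-Selectride (1.3 equiv); aq. NH4Cl
Reagents that add atoms: none
Why: Kinetic α′-deprotonation gives the cross-conjugated lithium dienolate, which undergoes Michael addition to the crotonyl terminus of 8 anti to the pseudoaxial OTBS (ring C6 trans to C4–O) through a Li-chelated closed transition state of an E-enolate with an E-enone (syn adduct, side-chain methine S); the side-chain ketone then stays masked as its lithium enolate while L-Selectride reduces the ring enone 1,2 from the face opposite the new α′-substituent to give the cis (1S) alcohol.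

**Step 7**
Reactants: 9; 10, curcumin (3 equiv, excess recovered)
Product: 11, the target carrying a TBS ether on the ring hydroxyl (curcumin mono-ether; ring 1R,4S,6R, side chain 2S)
Conditions: PPh3 (1.5 equiv), DIAD (1.5 equiv), THF, 0 °C → rt
Reagents that add atoms: none beyond the listed reactants
Why: Mitsunobu etherification (SN2 with inversion at the allylic carbinol) converts the cis-alcohol into the aryl ether trans to the side chain and cis to the silyloxy group, and because curcumin's two phenols are equivalent a statistical mono-etherification desymmetrises it without protecting groups.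

**Step 8**
Reactants: 11
Product: 12, bisabolocurcumin ether
Conditions: HF·pyridine, THF/pyridine, 0 °C → rt
Reagents that add atoms: none
Why: Buffered fluoride desilylation frees the allylic alcohol without affecting the allyl aryl ether, the enones or the base-sensitive β-diketone; no stereocentre is touched.

## Compound list

1 | 4-methoxy-2-methylphenol | COc1ccc(O)c(C)c1 | starting material
2 | 4,4-dimethoxy-2-methylcyclohexa-2,5-dien-1-one | COC1(OC)C=CC(=O)C(C)=C1 | intermediate
3 | 4,4-dimethoxy-2-methylcyclohex-2-en-1-one | COC1(OC)CCC(=O)C(C)=C1 | intermediate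
4 | (S)-4-hydroxy-3-methylcyclohex-2-en-1-one | O=C1C=C(C)[C@@H](O)CC1 | intermediate
5 | (S)-4-[(tert-butyldimethylsilyl)oxy]-3-methylcyclohex-2-en-1-one | O=C1C=C(C)[C@@H](O[Si](C)(C)C(C)(C)C)CC1 | intermediate
6 | (E)-but-2-enoyl chloride | C/C=C/C(=O)Cl | starting material
7 | 2-methylprop-1-enylmagnesium bromide | CC(C)=C[Mg]Br | starting material
8 | (E)-2-methylhepta-2,5-dien-4-one | C/C=C/C(=O)C=C(C)C | intermediate
9 | (1S,4S,6R)-4-[(tert-butyldimethylsilyl)oxy]-3-methyl-6-[(2S)-6-methyl-4-oxohept-5-en-2-yl]cyclohex-2-en-1-ol | O[C@@H]1C=C(C)[C@@H](O[Si](C)(C)C(C)(C)C)C[C@@H]1[C@@H](C)CC(=O)C=C(C)C | intermediate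
10 | curcumin, (1E,4Z,6E)-5-hydroxy-1,7-bis(4-hydroxy-3-methoxyphenyl)hepta-1,4,6-trien-3-one | COc1cc(/C=C/C(=O)/C=C(O)/C=C/c2ccc(O)c(OC)c2)ccc1O | starting material
11 | TBS ether of the target: (1E,4Z,6E)-7-[4-({(1R,4S,6R)-4-[(tert-butyldimethylsilyl)oxy]-3-methyl-6-[(2S)-6-methyl-4-oxohept-5-en-2-yl]cyclohex-2-en-1-yl}oxy)-3-methoxyphenyl]-5-hydroxy-1-(4-hydroxy-3-methoxyphenyl)hepta-1,4,6-trien-3-one | COc1cc(/C=C/C(=O)/C=C(O)/C=C/c2ccc(O[C@H]3C=C(C)[C@@H](O[Si](C)(C)C(C)(C)C)C[C@@H]3[C@@H](C)CC(=O)C=C(C)C)c(OC)c2)ccc1O | intermediate
12 | bisabolocurcumin ether: (1E,4Z,6E)-5-hydroxy-7-[4-({(1R,4S,6R)-4-hydroxy-3-methyl-6-[(2S)-6-methyl-4-oxohept-5-en-2-yl]cyclohex-2-en-1-yl}oxy)-3-methoxyphenyl]-1-(4-hydroxy-3-methoxyphenyl)hepta-1,4,6-trien-3-one | COc1cc(/C=C/C(=O)/C=C(O)/C=C/c2ccc(O[C@H]3C=C(C)[C@@H](O)C[C@@H]3[C@@H](C)CC(=O)C=C(C)C)c(OC)c2)ccc1O | target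

## Summary

Total steps: 8. Longest linear sequence: 7 (1 → 2 → 3 → 4 → 5 → 9 → 11 → 12); step 5 is a one-step side branch.

Three steps most likely to fail:

1. **Step 6 (one-pot Michael addition / masked-enolate reduction).** Risks are 1,2-addition or proton transfer to the dienone, a second intramolecular Michael giving a bicyclo[2.2.2]octanone, modest syn selectivity, and the wrong hydride face. Fallback: build the side chain in two stages. Use S-ethyl (E)-but-2-enethioate as the acceptor (clean 1,4-addition, no competing ketone), reduce and etherify as planned, then install the isobutenyl ketone by Pd-catalysed Fukuyama coupling of the thioester with (2-methylprop-1-enyl)zinc.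

2. **Step 7 (Mitsunobu on a hindered allylic alcohol with unprotected curcumin).** Risks are E2 elimination to the diene, SN2′ attack, alkylation at the curcumin enol or central carbon, and bis-ether formation. Fallback: etherify with vanillin instead (more acidic, a single nucleophilic site), then assemble the diarylheptanoid by boron-templated (Pabon) aldol condensation of that aldehyde with (E)-6-(4-hydroxy-3-methoxyphenyl)hex-5-ene-2,4-dione.

3. **Step 2 (mono-hydrogenation of the quinone monoketal).** Risks are over-reduction and reductive re-aromatisation to the phenol. Fallback: reach 5 without the monoketal. Start from 2-methylcyclohex-2-en-1-one (Birch reduction/hydrolysis of 2-methylanisole), do the CBS reduction and silylation, then introduce the ring ketone by allylic C–H oxidation (CrO3·3,5-dimethylpyrazole).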